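**Strategy**

The route rests on cutting the C2–C3 bond of the dihydrofuran ring (ring B; the benzene ring is ring A). The C3 carbinol, C2 and the exocyclic C(=CH2)CH2OAc carbon form a homoallylic alcohol whose C2 also carries the ring oxygen O1. This is the retron of an allene/aldehyde/organometal coupling. An achiral aryloxyallene with an ortho formyl group is therefore closed by a ligand-controlled nickel-catalysed alkylative cyclization with (acetoxymethyl)zinc bromide. In one operation this should form C2–C3, set both stereocentres cis, create the 1,1-disubstituted alkene and install the acetoxymethyl group. Angeloylation of the C3 hydroxyl and desilylation of the phenol complete the target.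

Key step: step 7

Remark on the chemistry: the sense of induction of the chiral nickel ligand in step 7 cannot be assigned in advance; the ligand enantiomer that leads to the (2R,3R) series is taken, and the same holds for the acyl-transfer catalyst of the fallback. Compound 1 and all reagents are taken as commercial.

**Route**

Step 1
Reactants: 1 1-(2,4-dimethoxyphenyl)ethanone
Product: 3 5-acetyl-2,4-dimethoxybenzaldehyde, via chloro(methoxy)methyl arene 2 (not isolated)
Conditions: Cl2CHOMe (1.5 equiv), TiCl4 (2.5 equiv), CH2Cl2, −10 to 0 °C; then ice water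
Reagents that add atoms: dichloromethyl methyl ether COC(Cl)Cl; water O
Why: Rieche formylation (electrophilic aromatic substitution) should go to C5 alone, because this position is para to one methoxy group, ortho to the other and meta to the acetyl group while C3 is flanked by both methoxy groups, and water then hydrolyses chloro ether 2 to the aldehyde.

Step 2
Reactants: 3 5-acetyl-2,4-dimethoxybenzaldehyde
Product: 4 5-acetyl-2,4-dihydroxybenzaldehyde
Conditions: BCl3 (3.5 equiv), CH2Cl2, −78 to 0 °C; then H2O
Reagents that add atoms: none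
Why: BCl3 cleaves aryl methyl ethers that stand ortho to a carbonyl group through a six-membered boron chelate (chelation-assisted ether cleavage), and here each methoxy group has such a neighbour, the formyl group for one and the acetyl group for the other.

Step 3
Reactants: 4 5-acetyl-2,4-dihydroxybenzaldehyde
Product: 5 1-[5-(dimethoxymethyl)-2,4-dihydroxyphenyl]ethanone
Conditions: HC(OMe)3 (3 equiv), MeOH, TsOH·H2O (2 mol%), 0 °C to rt; Et3N quench, used crude
Reagents that add atoms: trimethyl orthoformate COC(OC)OC
Why: Acid-catalysed acetalization takes the aldehyde and leaves the hydrogen-bonded, less electrophilic aryl ketone, which masks the formyl group against base and frees its neighbouring hydroxyl from the hydrogen bond that otherwise makes the two phenols alike.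

Step 4
Reactants: 5 1-[5-(dimethoxymethyl)-2,4-dihydroxyphenyl]ethanone
Product: 6 1-[5-(dimethoxymethyl)-2-hydroxy-4-(prop-2-yn-1-yloxy)phenyl]ethanone
Conditions: propargyl bromide (1.1 equiv), K2CO3 (1.2 equiv), acetone, 40 °C
Reagents that add atoms: propargyl bromide C#CCBr
Why: Williamson ether synthesis should occur at the only phenol that is not locked in a hydrogen bond to the acetyl group, the same selectivity that 2,4-dihydroxyacetophenone shows at its 4-hydroxyl.

Step 5
Reactants: 6 1-[5-(dimethoxymethyl)-2-hydroxy-4-(prop-2-yn-1-yloxy)phenyl]ethanone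
Product: 8 5-acetyl-4-hydroxy-2-(propa-1,2-dien-1-yloxy)benzaldehyde, via allenyl ether acetal 7 (not isolated)
Conditions: KOtBu (2.2 equiv), THF, 0 °C to rt; then aq. HCl to pH 3, THF, 0 °C, 10 min
Reagents that add atoms: water O
Why: Base-mediated propargyl-to-allenyl prototropic isomerization of the aryl propargyl ether (the first equivalent of base only forms the phenoxide) should give 7, and the acetal of this very electron-rich arene is then hydrolysed by dilute acid faster than the aryloxyallene is hydrated.

Step 6
Reactants: 8 5-acetyl-4-hydroxy-2-(propa-1,2-dien-1-yloxy)benzaldehyde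
Product: 9 5-acetyl-4-{[tert-butyl(dimethyl)silyl]oxy}-2-(propa-1,2-dien-1-yloxy)benzaldehyde
Conditions: TBSCl (1.3 equiv), imidazole (2.5 equiv), DMF, rt
Reagents that add atoms: tert-butyldimethylsilyl chloride CC(C)(C)[Si](C)(C)Cl
Why: Silyl ether formation at the single hydroxyl keeps the phenol from quenching the zinc reagent, from deactivating the para formyl group as a phenoxide and from being acylated in step 8.

Step 7
Reactants: 9 5-acetyl-4-{[tert-butyl(dimethyl)silyl]oxy}-2-(propa-1,2-dien-1-yloxy)benzaldehyde
Product: 10 2-[(2R,3R)-5-acetyl-6-{[tert-butyl(dimethyl)silyl]oxy}-3-hydroxy-2,3-dihydro-1-benzofuran-2-yl]prop-2-en-1-yl acetate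
Conditions: Ni(cod)2 (10 mol%), chiral spirobiindane phosphoramidite (SIPHOS-PE type, 12 mol%), AcOCH2ZnBr (2.0 equiv, from BrCH2OAc and Zn dust in THF), THF, 0 °C; then aqueous work-up at pH 7
Reagents that add atoms: (acetoxymethyl)zinc bromide CC(=O)OC[Zn]Br
Why: Proposed new method: zerovalent nickel binds the formyl C=O and the oxygen-bearing C=C of the allene and couples them by oxidative cyclization to a five-membered oxanickelacycle (Ni–O–C3–C2–C central), which makes the C2–C3 bond, and transmetalation from zinc followed by C–C reductive elimination places the acetoxymethyl group on the central allene carbon while the terminal carbon becomes the exocyclic methylene. The closest known reactions are the nickel-catalysed alkylative cyclization of allenyl aldehydes with organozincs, which gives cis homoallylic alcohols, and the enantioselective nickel and spiro phosphoramidite alkylative coupling of alkynes with aldehydes and Me2Zn; an aryloxyallene, an α-acyloxy zinc reagent and ligand control of the absolute sense have not been shown together. Ring B closes in the 5-exo-trig mode at the formyl carbon, and the central allene carbon stays outside the ring. C2 and C3 should come out cis because the C3–O and C2–C(central) bonds are both ring bonds of the nickelacycle fused to ring B and so lie on one face, and the absolute configuration (2R,3R) is set by the chiral ligand on nickel, which selects the face of the formyl group. The step needs attack at the oxygen-bearing allene carbon and not at the central one (ring B and not a six-membered ring), which the exo mode of the short tether favours, reaction at the formyl and not the acetyl group, which only the ortho position allows, and no ionization of the new allylic acetate or loss of aryloxide from the alkenylnickel, which the low temperature and the anti arrangement of O1 to nickel in the bicyclic nickelacycle should hold back.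

Step 8
Reactants: 10 2-[(2R,3R)-5-acetyl-6-{[tert-butyl(dimethyl)silyl]oxy}-3-hydroxy-2,3-dihydro-1-benzofuran-2-yl]prop-2-en-1-yl acetate
Product: 11 (2R,3R)-5-acetyl-2-[3-(acetyloxy)prop-1-en-2-yl]-6-{[tert-butyl(dimethyl)silyl]oxy}-2,3-dihydro-1-benzofuran-3-yl (2Z)-2-methylbut-2-enoate
Conditions: angelic acid (1.5 equiv), 2,4,6-trichlorobenzoyl chloride (1.5 equiv), Et3N (3 equiv), toluene, rt, 2 h; then 10, DMAP (0.3 equiv), 0 °C to rt
Reagents that add atoms: angelic acid C/C=C(/C)C(=O)O
Why: Yamaguchi esterification should acylate the C3 hydroxyl with retention because the C3–O bond is not touched, DMAP attacks the mixed anhydride at the unhindered angeloyl carbonyl, and the low DMAP loading and temperature limit Z-to-E isomerization of the angelate and base-induced elimination to the benzofuran.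

Step 9
Reactants: 11 (2R,3R)-5-acetyl-2-[3-(acetyloxy)prop-1-en-2-yl]-6-{[tert-butyl(dimethyl)silyl]oxy}-2,3-dihydro-1-benzofuran-3-yl (2Z)-2-methylbut-2-enoate
Product: 12 (2R,3R)-5-acetyl-2-[3-(acetyloxy)prop-1-en-2-yl]-6-hydroxy-2,3-dihydro-1-benzofuran-3-yl (2Z)-2-methylbut-2-enoate
Conditions: KHF2 (2 equiv), MeOH, rt
Reagents that add atoms: none
Why: Fluoride-induced desilylation cleaves the aryl silyl ether, which the ortho acetyl group makes especially labile, under weakly acidic conditions in which the alkyl esters survive and no free phenoxide can expel the para-related benzylic angelate.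

**Compound list**

1 | 1-(2,4-dimethoxyphenyl)ethanone | CC(=O)c1ccc(OC)cc1OC | starting material
2 | 1-{5-[chloro(methoxy)methyl]-2,4-dimethoxyphenyl}ethanone | CC(=O)c1cc(C(Cl)OC)c(OC)cc1OC | intermediate (not isolated)
3 | 5-acetyl-2,4-dimethoxybenzaldehyde | CC(=O)c1cc(C=O)c(OC)cc1OC | intermediate
4 | 5-acetyl-2,4-dihydroxybenzaldehyde | CC(=O)c1cc(C=O)c(O)cc1O | intermediate
5 | 1-[5-(dimethoxymethyl)-2,4-dihydroxyphenyl]ethanone | CC(=O)c1cc(C(OC)OC)c(O)cc1O | intermediate
6 | 1-[5-(dimethoxymethyl)-2-hydroxy-4-(prop-2-yn-1-yloxy)phenyl]ethanone | CC(=O)c1cc(C(OC)OC)c(OCC#C)cc1O | intermediate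
7 | 1-[5-(dimethoxymethyl)-2-hydroxy-4-(propa-1,2-dien-1-yloxy)phenyl]ethanone | CC(=O)c1cc(C(OC)OC)c(OC=C=C)cc1O | intermediate (not isolated)
8 | 5-acetyl-4-hydroxy-2-(propa-1,2-dien-1-yloxy)benzaldehyde | CC(=O)c1cc(C=O)c(OC=C=C)cc1O | intermediate
9 | 5-acetyl-4-{[tert-butyl(dimethyl)silyl]oxy}-2-(propa-1,2-dien-1-yloxy)benzaldehyde | CC(=O)c1cc(C=O)c(OC=C=C)cc1O[Si](C)(C)C(C)(C)C | intermediate
10 | 2-[(2R,3R)-5-acetyl-6-{[tert-butyl(dimethyl)silyl]oxy}-3-hydroxy-2,3-dihydro-1-benzofuran-2-yl]prop-2-en-1-yl acetate (2,3-cis) | C=C(COC(C)=O)[C@H]1Oc2cc(O[Si](C)(C)C(C)(C)C)c(C(C)=O)cc2[C@H]1O | intermediate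
11 | (2R,3R)-5-acetyl-2-[3-(acetyloxy)prop-1-en-2-yl]-6-{[tert-butyl(dimethyl)silyl]oxy}-2,3-dihydro-1-benzofuran-3-yl (2Z)-2-methylbut-2-enoate | C=C(COC(C)=O)[C@H]1Oc2cc(O[Si](C)(C)C(C)(C)C)c(C(C)=O)cc2[C@H]1OC(=O)/C(C)=C\C | intermediate
12 | (2R,3R)-5-acetyl-2-[3-(acetyloxy)prop-1-en-2-yl]-6-hydroxy-2,3-dihydro-1-benzofuran-3-yl (2Z)-2-methylbut-2-enoate (CNP0323250.1, 2,3-cis) | C=C(COC(C)=O)[C@H]1Oc2cc(O)c(C(C)=O)cc2[C@H]1OC(=O)/C(C)=C\C | target

**Step count and risks**

Total steps: 9. Longest linear sequence: 9 steps (1 to 12).

The three steps most likely to fail: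

1. Step 7 (bears the label). The ligand may discriminate the two faces of the formyl group poorly, may divert C–C bond formation to the central allene carbon, or the zerovalent nickel may go on to ionize the allylic acetate it has just made. The fallback uses known chemistry and sets out from 9. The cyclization is run under the ligand-free conditions established for allenyl aldehydes (Ni(cod)2 10 mol%, AcOCH2ZnBr, THF, 0 °C), which should give the racemic cis alcohol, that is 10 together with its enantiomer 2-[(2S,3S)-5-acetyl-6-{[tert-butyl(dimethyl)silyl]oxy}-3-hydroxy-2,3-dihydro-1-benzofuran-2-yl]prop-2-en-1-yl acetate F1. Acylative kinetic resolution of this benzylic alcohol with benzotetramisole (5 mol%), isobutyric anhydride (0.55 equiv) and iPr2NEt in CHCl3 at 0 °C should convert the unwanted enantiomer into (2S,3S)-5-acetyl-2-[3-(acetyloxy)prop-1-en-2-yl]-6-{[tert-butyl(dimethyl)silyl]oxy}-2,3-dihydro-1-benzofuran-3-yl 2-methylpropanoate F2 and leave 10. Chromatography separates the two, and the route is rejoined at 10.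

2. Step 8. The angeloyl unit may isomerize from Z to E through reversible conjugate addition of DMAP, and the new benzylic ester may undergo base-induced anti elimination toward the benzofuran. The fallback sets out from 10 and builds the Z alkene after the ester bond. 10 is esterified with 2-[bis(2-methylphenoxy)phosphoryl]propanoic acid (DCC, DMAP 5 mol%, CH2Cl2, 0 °C) to give (2R,3R)-5-acetyl-2-[3-(acetyloxy)prop-1-en-2-yl]-6-{[tert-butyl(dimethyl)silyl]oxy}-2,3-dihydro-1-benzofuran-3-yl 2-[bis(2-methylphenoxy)phosphoryl]propanoate F3. A Z-selective Horner–Wadsworth–Emmons reaction with acetaldehyde (NaH, THF, −78 °C) should then give the angelate, and the route is rejoined at 11.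

3. Step 5. The allenyl ether may isomerize further to the 1-propynyl ether, the labile acetal may be lost early so that the acetyl enolate condenses with the freed aldehyde, or acid may hydrate the allenyl ether while the acetal is cleaved. The fallback sets out from 4 and masks the formyl group by its oxidation level, so that no acid is needed once the allene is in place. NaBH4 (EtOH, 0 °C) should reduce only the aldehyde and give 1-[2,4-dihydroxy-5-(hydroxymethyl)phenyl]ethanone F4. Alkylation with propargyl bromide and K2CO3 in acetone, again at the phenol that is not hydrogen-bonded, gives 1-[2-hydroxy-5-(hydroxymethyl)-4-(prop-2-yn-1-yloxy)phenyl]ethanone F5. KOtBu in THF isomerizes it to 1-[2-hydroxy-5-(hydroxymethyl)-4-(propa-1,2-dien-1-yloxy)phenyl]ethanone F6. MnO2 in CH2Cl2 at rt oxidizes the benzylic alcohol under neutral conditions, and the route is rejoined at 8.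

Further compounds

F1 | step 7 | 2-[(2S,3S)-5-acetyl-6-{[tert-butyl(dimethyl)silyl]oxy}-3-hydroxy-2,3-dihydro-1-benzofuran-2-yl]prop-2-en-1-yl acetate | C=C(COC(C)=O)[C@@H]1Oc2cc(O[Si](C)(C)C(C)(C)C)c(C(C)=O)cc2[C@@H]1O
F2 | step 7 | (2S,3S)-5-acetyl-2-[3-(acetyloxy)prop-1-en-2-yl]-6-{[tert-butyl(dimethyl)silyl]oxy}-2,3-dihydro-1-benzofuran-3-yl 2-methylpropanoate | C=C(COC(C)=O)[C@@H]1Oc2cc(O[Si](C)(C)C(C)(C)C)c(C(C)=O)cc2[C@@H]1OC(=O)C(C)C
F3 | step 8 | (2R,3R)-5-acetyl-2-[3-(acetyloxy)prop-1-en-2-yl]-6-{[tert-butyl(dimethyl)silyl]oxy}-2,3-dihydro-1-benzofuran-3-yl 2-[bis(2-methylphenoxy)phosphoryl]propanoate | C=C(COC(C)=O)[C@H]1Oc2cc(O[Si](C)(C)C(C)(C)C)c(C(C)=O)cc2[C@H]1OC(=O)C(C)P(=O)(Oc1ccccc1C)Oc1ccccc1C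
F4 | step 5 | 1-[2,4-dihydroxy-5-(hydroxymethyl)phenyl]ethanone | CC(=O)c1cc(CO)c(O)cc1O
F5 | step 5 | 1-[2-hydroxy-5-(hydroxymethyl)-4-(prop-2-yn-1-yloxy)phenyl]ethanone | CC(=O)c1cc(CO)c(OCC#C)cc1O
F6 | step 5 | 1-[2-hydroxy-5-(hydroxymethyl)-4-(propa-1,2-dien-1-yloxy)phenyl]ethanone | CC(=O)c1cc(CO)c(OC=C=C)cc1O
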